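**Retrosynthetic overview**

1. Locants: C1 (OMe), C2 (OH), C3 (OBz), C4 (OH), C5 (alkene carbon carrying C6H2OBz), C5a (alkene CH). The plan rests on the vicinal C3–O/C4–O pair lying directly beside the substituted alkene carbon C5 of the one carbocycle, which is the oxygenation pattern of an arene 2,3-cis-dihydrodiol.
2. Late disconnections: the C2–O PMB ether (removed last), the C6–O benzoate, the C5–C6 bond (Stille hydroxymethylation of a C5 vinyl bromide), the C4 configuration (oxidation to the enone, then reduction), and the C3–O benzoate.
3. Middle: C1–OMe and C2–OH come from trans opening at allylic C1 of a β-epoxide across C1/C2, placed anti to a C3/C4 acetonide.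
4. Earliest: both C3–O and C4–O bonds and the first two stereocentres come from enzymatic cis-dihydroxylation of bromobenzene, whose bromine marks C5.
5. Ring order: no carbocycle is built. The cyclohexene is the dearomatised benzene ring (step 1); only a dioxolane (step 2) and an oxirane (step 3) are closed temporarily and opened again.

Key step: step 1

Remark on conventions and one assumption: α is the ring face that carries the C1 methoxy and C3 benzoate in the target, β the face of its C2 and C4 hydroxyls. The toluene-dioxygenase strain E. coli JM109(pDTG601) is treated as a standard laboratory biocatalyst, so bromobenzene is the actual starting material.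

**Route**

Step 1
Reactants: 1 bromobenzene
Product: 2 (1S,2S)-3-bromocyclohexa-3,5-diene-1,2-diol (3α,4α-diol, Br on C5)
Conditions: E. coli JM109(pDTG601) whole cells (toluene dioxygenase, IPTG-induced), aerated glucose-fed fermentation, pH 7, 35 °C; EtOAc extraction
Reagents that add atoms: dioxygen, O=O
Why: The Rieske-type toluene dioxygenase passes two electrons from NADH through its reductase and ferredoxin to a mononuclear non-heme iron centre, which binds O2 and delivers both oxygen atoms to one face of the bond next to bromine, so the future C3–O and C4–O bonds form suprafacially and the cis-dihydrodiol is released without rearomatisation because the strain lacks the diol dehydrogenase. This is the established microbial arene cis-dihydroxylation of monosubstituted benzenes, for which bromobenzene is a routine substrate. No ring is closed; the benzene ring simply becomes the cyclohexadiene that is carried through to the target. Both new stereocentres are fixed by the active-site pocket, which binds the arene with the halogen in one orientation and is expected to give the (1S,2S) diol as essentially a single enantiomer, the S carbinol remote from bromine already having the configuration of C3 in the target. The step needs regioselectivity for the bond adjacent to bromine and enantioface selectivity, and both are supplied by the enzyme, while the same bromine later serves as the handle for C6 and deactivates its own alkene. The diol dehydrates to bromophenols under acid, so it should be extracted under neutral to slightly basic conditions and protected at once.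

Step 2
Reactants: 2 (1S,2S)-3-bromocyclohexa-3,5-diene-1,2-diol
Product: 3 (3aS,7aS)-4-bromo-2,2-dimethyl-3a,7a-dihydro-1,3-benzodioxole (3α,4α-O-isopropylidene diene)
Conditions: 2,2-dimethoxypropane, p-TsOH·H2O (cat.), acetone, rt; Et3N quench
Reagents that add atoms: 2,2-dimethoxypropane, COC(C)(C)OC
Why: Acid-catalysed transketalisation closes the cis-fused dioxolane on the cis-diol, which stops dehydration to phenol and shields the α face of the diene for the next step.

Step 3
Reactants: 3 (3aS,7aS)-4-bromo-2,2-dimethyl-3a,7a-dihydro-1,3-benzodioxole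
Product: 4 1β,2β-epoxy-5-bromo-3α,4α-O-isopropylidenecyclohex-5(5a)-ene (oxirane anti to the acetonide)
Conditions: mCPBA, CH2Cl2, 0 °C → rt (3 used freshly prepared)
Reagents that add atoms: mCPBA (3-chloroperoxybenzoic acid), OOC(=O)c1cccc(Cl)c1
Why: Prilezhaev epoxidation should take place at the disubstituted C1=C2 alkene because the C5=C5a alkene is deactivated by bromine, and the peracid approaches the β face away from the acetonide, which sets C1 and C2.

Step 4
Reactants: 4 1β,2β-epoxy-5-bromo-3α,4α-O-isopropylidenecyclohex-5(5a)-ene
Product: 5 5-bromo-3α,4α-O-isopropylidene-1α-methoxycyclohex-5(5a)-en-2β-ol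
Conditions: MeOH (10 equiv), camphorsulfonic acid (10 mol %), CH2Cl2, 0 °C → rt
Reagents that add atoms: methanol, CO
Why: Acid-catalysed opening of the vinyl oxirane occurs at allylic C1, which best supports positive charge (C2 is inductively deactivated and shielded by the neighbouring dioxolane oxygen), with inversion, so methanol enters on the α face and the C2 hydroxyl stays β.

Step 5
Reactants: 5 5-bromo-3α,4α-O-isopropylidene-1α-methoxycyclohex-5(5a)-en-2β-ol
Product: 6 5-bromo-3α,4α-O-isopropylidene-1α-methoxy-2β-(4-methoxybenzyloxy)cyclohex-5(5a)-ene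
Conditions: NaH, 4-methoxybenzyl chloride, Bu4NI (cat.), DMF, 0 °C → rt
Reagents that add atoms: 4-methoxybenzyl chloride, COc1ccc(CCl)cc1
Why: Williamson etherification of the only free hydroxyl gives a PMB ether that tolerates the acid, oxidant, hydride and palladium steps ahead and can be removed at the end under neutral oxidative conditions that do not move benzoates.

Step 6
Reactants: 6 5-bromo-3α,4α-O-isopropylidene-1α-methoxy-2β-(4-methoxybenzyloxy)cyclohex-5(5a)-ene
Product: 7 5-bromo-1α-methoxy-2β-(4-methoxybenzyloxy)cyclohex-5(5a)-ene-3α,4α-diol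
Conditions: AcOH/H2O (4:1), 50 °C
Reagents that add atoms: none
Why: Acid-catalysed acetal hydrolysis frees the C3/C4 cis-diol, while the PMB ether, the allylic methyl ether and the vinyl bromide tolerate warm aqueous acetic acid.

Step 7
Reactants: 7 5-bromo-1α-methoxy-2β-(4-methoxybenzyloxy)cyclohex-5(5a)-ene-3α,4α-diol; 8 benzoyl chloride
Product: 9 3α-benzoyloxy-5-bromo-1α-methoxy-2β-(4-methoxybenzyloxy)cyclohex-5(5a)-en-4α-ol
Conditions: BzCl (1.05 equiv), pyridine, CH2Cl2, −40 → −20 °C
Reagents that add atoms: benzoyl chloride (8), O=C(Cl)c1ccccc1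
Why: Regioselective acylation of a cis-1,2-diol: in the half-chair with the C1, C2 and C3 substituents equatorial the C3 hydroxyl is equatorial while the C4 hydroxyl is pseudoaxial and pressed against the C5 bromine, so one equivalent of acyl chloride at low temperature should esterify O3 (the equatorial-over-axial preference familiar from pyranoside cis-diols).

Step 8
Reactants: 9 3α-benzoyloxy-5-bromo-1α-methoxy-2β-(4-methoxybenzyloxy)cyclohex-5(5a)-en-4α-ol
Product: 10 3α-benzoyloxy-5-bromo-1α-methoxy-2β-(4-methoxybenzyloxy)cyclohex-5(5a)-en-4-one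
Conditions: Dess–Martin periodinane, CH2Cl2, 0 °C → rt; crude enone taken on directly
Reagents that add atoms: none
Why: Dess–Martin oxidation converts the remaining secondary C4 alcohol into the α-bromo enone under non-basic conditions that avoid benzoate migration, enolisation at C3 and β-elimination, and deliberately erases the wrong C4 configuration.

Step 9
Reactants: 10 3α-benzoyloxy-5-bromo-1α-methoxy-2β-(4-methoxybenzyloxy)cyclohex-5(5a)-en-4-one
Product: 11 3α-benzoyloxy-5-bromo-1α-methoxy-2β-(4-methoxybenzyloxy)cyclohex-5(5a)-en-4β-ol
Conditions: NaBH4, CeCl3·7H2O, MeOH/THF, −78 °C; cold aq. NH4Cl quench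
Reagents that add atoms: none
Why: Luche 1,2-reduction: with the C1, C2 and C3 substituents all equatorial in the enone half-chair, the small cerium-activated methoxyborohydride should attack the carbonyl axially from the α face to give the pseudoequatorial 4β-alcohol trans to the C3 benzoate, and the vinyl bromide and ester are untouched at −78 °C.

Step 10
Reactants: 11 3α-benzoyloxy-5-bromo-1α-methoxy-2β-(4-methoxybenzyloxy)cyclohex-5(5a)-en-4β-ol; 12 (tributylstannyl)methanol
Product: 13 3α-benzoyloxy-5-(hydroxymethyl)-1α-methoxy-2β-(4-methoxybenzyloxy)cyclohex-5(5a)-en-4β-ol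
Conditions: Pd(PPh3)4 (10 mol %), 12 (1.5 equiv), degassed toluene, 100 °C
Reagents that add atoms: (tributylstannyl)methanol (12), CCCC[Sn](CCCC)(CCCC)CO
Why: Stille coupling: oxidative addition of zerovalent palladium into the vinyl C5–Br bond, transfer of the hydroxymethyl group from tin and reductive elimination form C5–C6 without moving the alkene, under neutral conditions that leave the benzoate, the PMB ether and the free alcohol alone; no stereocentre is involved.

Step 11
Reactants: 13 3α-benzoyloxy-5-(hydroxymethyl)-1α-methoxy-2β-(4-methoxybenzyloxy)cyclohex-5(5a)-en-4β-ol; 8 benzoyl chloride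
Product: 14 3α-benzoyloxy-5-(benzoyloxymethyl)-1α-methoxy-2β-(4-methoxybenzyloxy)cyclohex-5(5a)-en-4β-ol
Conditions: BzCl (1.05 equiv), 2,4,6-collidine, CH2Cl2, −78 → −30 °C
Reagents that add atoms: benzoyl chloride (8), O=C(Cl)c1ccccc1
Why: Chemoselective acylation of the primary allylic C6 hydroxyl over the secondary C4 hydroxyl, which is flanked by the C3 benzoate and the fully substituted C5, using one equivalent of acyl chloride and a hindered weak base at low temperature.

Step 12
Reactants: 14 3α-benzoyloxy-5-(benzoyloxymethyl)-1α-methoxy-2β-(4-methoxybenzyloxy)cyclohex-5(5a)-en-4β-ol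
Product: 15 target, [(3S,4R,5R,6S)-5-benzoyloxy-4,6-dihydroxy-3-methoxycyclohex-1-en-1-yl]methyl benzoate (1α-OMe, 2β-OH, 3α-OBz, 4β-OH)
Conditions: DDQ, CH2Cl2/pH 7 phosphate buffer (10:1), 0 °C → rt
Reagents that add atoms: none
Why: Oxidative PMB cleavage (hydride abstraction to the oxocarbenium ion, then hydrolysis) frees the C2 hydroxyl under neutral conditions that should not move the C3 benzoate to O2 or O4, and the inductively deactivated allylic alcohol and allylic methyl ether should react far more slowly than the electron-rich benzyl ether.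

**Compound list**

1 | bromobenzene | Brc1ccccc1 | starting material
2 | (1S,2S)-3-bromocyclohexa-3,5-diene-1,2-diol | BrC1=CC=C[C@H](O)[C@@H]1O | intermediate
3 | (3aS,7aS)-4-bromo-2,2-dimethyl-3a,7a-dihydro-1,3-benzodioxole | BrC1=CC=C[C@@H]2OC(C)(C)O[C@H]12 | intermediate
4 | 1β,2β-epoxy-5-bromo-3α,4α-O-isopropylidenecyclohex-5(5a)-ene | BrC1=C[C@H]2O[C@H]2[C@@H]3OC(C)(C)O[C@H]13 | intermediate
5 | 5-bromo-3α,4α-O-isopropylidene-1α-methoxycyclohex-5(5a)-en-2β-ol | CO[C@@H]1[C@@H](O)[C@@H]2OC(C)(C)O[C@@H]2C(Br)=C1 | intermediate
6 | 2β-O-(4-methoxybenzyl) ether of 5 | CO[C@@H]1[C@@H](OCc3ccc(OC)cc3)[C@@H]2OC(C)(C)O[C@@H]2C(Br)=C1 | intermediate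
7 | 5-bromo-1α-methoxy-2β-(4-methoxybenzyloxy)cyclohex-5(5a)-ene-3α,4α-diol | CO[C@@H]1[C@@H](OCc2ccc(OC)cc2)[C@H](O)[C@H](O)C(Br)=C1 | intermediate
8 | benzoyl chloride | O=C(Cl)c1ccccc1 | starting material
9 | 3α-O-benzoate of 7 (4α-OH free) | CO[C@@H]1[C@@H](OCc2ccc(OC)cc2)[C@H](OC(=O)c2ccccc2)[C@H](O)C(Br)=C1 | intermediate
10 | 3α-benzoyloxy-5-bromo-1α-methoxy-2β-(4-methoxybenzyloxy)cyclohex-5(5a)-en-4-one | CO[C@@H]1[C@@H](OCc2ccc(OC)cc2)[C@H](OC(=O)c2ccccc2)C(=O)C(Br)=C1 | intermediate
11 | 3α-benzoyloxy-5-bromo-1α-methoxy-2β-(4-methoxybenzyloxy)cyclohex-5(5a)-en-4β-ol | CO[C@@H]1[C@@H](OCc2ccc(OC)cc2)[C@H](OC(=O)c2ccccc2)[C@@H](O)C(Br)=C1 | intermediate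
12 | (tributylstannyl)methanol | CCCC[Sn](CCCC)(CCCC)CO | starting material
13 | 3α-benzoyloxy-5-(hydroxymethyl)-1α-methoxy-2β-(4-methoxybenzyloxy)cyclohex-5(5a)-en-4β-ol | CO[C@@H]1[C@@H](OCc2ccc(OC)cc2)[C@H](OC(=O)c2ccccc2)[C@@H](O)C(CO)=C1 | intermediate
14 | 3α-benzoyloxy-5-(benzoyloxymethyl)-1α-methoxy-2β-(4-methoxybenzyloxy)cyclohex-5(5a)-en-4β-ol | CO[C@@H]1[C@@H](OCc2ccc(OC)cc2)[C@H](OC(=O)c2ccccc2)[C@@H](O)C(COC(=O)c2ccccc2)=C1 | intermediate
15 | [(3S,4R,5R,6S)-5-benzoyloxy-4,6-dihydroxy-3-methoxycyclohex-1-en-1-yl]methyl benzoate | CO[C@@H]1[C@@H](O)[C@H](OC(=O)c2ccccc2)[C@@H](O)C(COC(=O)c2ccccc2)=C1 | target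

**Step count and risks**

Total step count: 12. Longest linear sequence: 12 steps, from bromobenzene 1 to target 15.

Steps most likely to fail:

Step 7. What may go wrong is acylation at the pseudoaxial C4 hydroxyl or at both hydroxyls, or base-promoted benzoyl migration between the two cis oxygens, so that the C3 ester is not obtained cleanly. The fallback sets out from diol 7 and replaces regioselective acylation by chemoselective oxidation. Activated MnO2 in CH2Cl2 at rt should oxidise only the allylic C4 carbinol to give 5-bromo-3α-hydroxy-1α-methoxy-2β-(4-methoxybenzyloxy)cyclohex-5(5a)-en-4-one F1. Its single remaining hydroxyl is then benzoylated with benzoyl chloride 8 and pyridine with catalytic DMAP at 0 °C, and the route is rejoined at enone 10.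

Step 9. What may go wrong is hydride delivery to the β face (equatorial attack), which would return the cis alcohol, or migration of the benzoate from O3 to the new C4 alkoxide before the quench. The fallback sets out from cis-alcohol 9, bypasses steps 8 and 9, and inverts C4 by substitution instead of by reduction. Mitsunobu reaction with chloroacetic acid (PPh3, DIAD, THF, 0 °C → rt) should give 3α-benzoyloxy-5-bromo-4β-(chloroacetoxy)-1α-methoxy-2β-(4-methoxybenzyloxy)cyclohex-5(5a)-ene F2; the cis benzoate cannot participate from the face of the leaving group. Thiourea in EtOH at 50 °C then removes the chloroacetate in the presence of the benzoate, and the route is rejoined at alcohol 11.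

Step 10. What may go wrong is slow transfer of the sp3 hydroxymethyl group from tin, which would let protodebromination, homocoupling or thermal benzoyl migration from O3 to O4 compete during prolonged heating. The fallback sets out from bromide 11 and brings in C6 as carbon monoxide. Palladium-catalysed reductive carbonylation (CO at 1–3 atm, Bu3SnH added slowly by syringe pump, Pd(PPh3)4, THF, 50 °C) should give 3α-benzoyloxy-4β-hydroxy-1α-methoxy-2β-(4-methoxybenzyloxy)cyclohex-5(5a)-ene-5-carbaldehyde F3. Luche reduction of this enal (NaBH4, CeCl3·7H2O, MeOH, −78 °C), which spares the benzoate, rejoins the route at allylic alcohol 13.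

**Further compounds**

F1 | step 7 | 5-bromo-3α-hydroxy-1α-methoxy-2β-(4-methoxybenzyloxy)cyclohex-5(5a)-en-4-one | CO[C@@H]1[C@@H](OCc2ccc(OC)cc2)[C@H](O)C(=O)C(Br)=C1
F2 | step 9 | 3α-benzoyloxy-5-bromo-4β-(chloroacetoxy)-1α-methoxy-2β-(4-methoxybenzyloxy)cyclohex-5(5a)-ene | CO[C@@H]1[C@@H](OCc2ccc(OC)cc2)[C@H](OC(=O)c2ccccc2)[C@@H](OC(=O)CCl)C(Br)=C1
F3 | step 10 | 3α-benzoyloxy-4β-hydroxy-1α-methoxy-2β-(4-methoxybenzyloxy)cyclohex-5(5a)-ene-5-carbaldehyde | CO[C@@H]1[C@@H](OCc2ccc(OC)cc2)[C@H](OC(=O)c2ccccc2)[C@@H](O)C(C=O)=C1
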